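**Plan**

- Last cuts: the five O-benzyl ethers, then the C3–H bond, which is traced back to a C3 allyl ester that leaves as CO2 and propene.
- Strategic cut: C3–C4 of ring C. Ring C holds an α-ketol, C4(=O)–C3(OH), with C4 bonded to ring-A carbon C4a. This is a benzoin pattern between a ring-A aryl aldehyde (C4) and a C3 carbonyl tethered through O1–C2; the C3 ester makes that carbonyl a keto ester.
- Further cuts: O1–C2 (phenol plus α-chloro keto ester), C2–C3 (Darzens union) and the two ring-A–CH2 bonds at C6 and C8 (Friedel–Crafts).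
- Forward order: ring A is fully substituted first, the C2–C3 unit is made separately, both are joined at O1–C2, and ring C closes last through C3–C4.
- Stereochemistry: C2 (R) comes from a chiral triazolium carbene acting on the racemising keto ester (dynamic kinetic resolution). C3 (R) is fixed after decarboxylation by ketonisation to the 2,3-trans ketol.

Key step: step 6

Remark: keto ester 11 is drawn as the ketone although it should rest largely as its enol; which antipode of the triazolium salt, (5aR,10bS)-2-(pentafluorophenyl)-5a,10b-dihydro-4H,6H-indeno[2,1-b][1,2,4]triazolo[4,3-d][1,4]oxazin-2-ium tetrafluoroborate or its mirror image (both from commercial cis-1-amino-2-indanol), leads to 2R must be settled in a pilot run.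

**Step 1**
Reactants: 1 2,4,6-trihydroxybenzaldehyde; 2 4-benzyloxybenzyl alcohol (2.2 equiv)
Product: 3 3,5-bis(4-benzyloxybenzyl)-2,4,6-trihydroxybenzaldehyde
Conditions: BF3·OEt2 (0.2 equiv), 1,4-dioxane, 23 °C, slow addition of 2
Reagents that add atoms: none
Why: Double Friedel–Crafts benzylation in which the 4-alkoxybenzyl cation is captured at C3 and C5, the only free and doubly hydroxyl-activated ring positions, while O-benzylation by this cation is reversible under acid and the chelated formyl group is a far weaker electrophile.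

**Step 2**
Reactants: 3 3,5-bis(4-benzyloxybenzyl)-2,4,6-trihydroxybenzaldehyde
Product: 4 2,4-bis(benzyloxy)-3,5-bis(4-benzyloxybenzyl)-6-hydroxybenzaldehyde
Conditions: BnBr (2.1 equiv), K2CO3 (2.2 equiv), DMF, 23 °C
Reagents that add atoms: benzyl bromide, BrCc1ccccc1
Why: Williamson etherification in which the para hydroxyl (most acidic) and one of the two equivalent ortho hydroxyls react, while the last hydroxyl, then strongly hydrogen-bonded to the formyl group and flanked by a benzyl group, should be spared at two equivalents of benzyl bromide.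

**Step 3**
Reactants: 5 dichloroacetic acid; 6 allyl alcohol
Product: 7 allyl dichloroacetate
Conditions: TsOH·H2O (cat.), toluene, reflux, Dean–Stark
Reagents that add atoms: none
Why: Fischer esterification driven by azeotropic removal of water, the allyl ester being chosen because palladium can later remove it without touching benzyl ethers.

**Step 4**
Reactants: 7 allyl dichloroacetate; 8 4-benzyloxybenzaldehyde
Product: 10 allyl 3-chloro-3-(4-benzyloxyphenyl)-2-oxopropanoate (racemic), via chloroglycidate 9 (not isolated)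
Conditions: t-BuOK (1.05 equiv), THF, −40 → 23 °C
Reagents that add atoms: none
Why: Darzens condensation of the dichloroacetate enolate with the aldehyde gives α-chloroglycidate 9, which, as is usual for aryl α-chloroglycidates and helped here by the 4-alkoxyphenyl group, opens at the benzylic carbon with chloride shift to the β-chloro α-keto ester, whose single stereocentre is racemic and labile and needs no control.

**Step 5**
Reactants: 4 2,4-bis(benzyloxy)-3,5-bis(4-benzyloxybenzyl)-6-hydroxybenzaldehyde; 10 allyl 3-chloro-3-(4-benzyloxyphenyl)-2-oxopropanoate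
Product: 11 allyl 3-(4-benzyloxyphenyl)-3-[3,5-bis(benzyloxy)-2,4-bis(4-benzyloxybenzyl)-6-formylphenoxy]-2-oxopropanoate (racemic)
Conditions: K2CO3 (1.1 equiv), NaI (0.1 equiv), acetone, 0 → 23 °C, 10 added slowly
Reagents that add atoms: none
Why: Williamson-type displacement at an α-halo ketone, in which the phenoxide of 4 attacks the doubly activated (benzylic and α-keto) carbon with iodide exchange speeding substitution, and the new centre (the future C2) is deliberately left racemic because it equilibrates through the enol.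

**Step 6**
Reactants: 11 allyl 3-(4-benzyloxyphenyl)-3-[3,5-bis(benzyloxy)-2,4-bis(4-benzyloxybenzyl)-6-formylphenoxy]-2-oxopropanoate (racemic)
Product: 12 allyl (2R,3R)-5,7-bis(benzyloxy)-6,8-bis(4-benzyloxybenzyl)-2-(4-benzyloxyphenyl)-3-hydroxy-4-oxochromane-3-carboxylate
Conditions: chiral aminoindanol-derived N-C6F5 triazolium tetrafluoroborate (15 mol %), K2CO3 (1 equiv), MTBE, 23 °C, argon
Reagents that add atoms: none
Why: Proposed new method: the carbene adds to the only aldehyde (C4, on ring A), proton transfer gives the Breslow enaminol, and this acyl-anion equivalent attacks the tethered C3 keto group, forming C3–C4 and closing ring C in a 6-exo-trig mode before the catalyst is released. The closest known reaction types are the carbene-catalysed aldehyde–ketone benzoin cyclisation that gives 3-hydroxychroman-4-ones and the dynamic kinetic crossed benzoin of racemising β-stereogenic α-keto esters; they are merged here in one substrate. C3 is set by the chiral triazolium, which selects one face of the keto carbonyl. C2 is set by dynamic kinetic resolution: 11 racemises through its enol under K2CO3 and only the epimer that can place the 2-aryl group pseudo-equatorial in the chair-like closure reacts fast, so catalyst control at C3 is relayed to C2. The step needs the ring-A aldehyde to be the only acyl donor, which the substrate secures because the keto ester has no formyl hydrogen and so can neither form an acyl-anion equivalent nor expel the ring-A aryloxide by internal redox, the likely fate of an α-aryloxy aldehyde acceptor; it also needs benzoin to beat aldol, which the fully substituted, hindered enol carbon favours. With no hydrogen at C3 the product cannot enolise, ring-open or epimerise under the basic conditions.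

**Step 7**
Reactants: 12 allyl (2R,3R)-5,7-bis(benzyloxy)-6,8-bis(4-benzyloxybenzyl)-2-(4-benzyloxyphenyl)-3-hydroxy-4-oxochromane-3-carboxylate
Product: 15 penta-O-benzyl gericudranin D, via keto acid 13 (not isolated), via enediol 14 (not isolated)
Conditions: Pd(OAc)2 (5 mol %), PPh3 (12 mol %), HCO2H (5 equiv), 1,4-dioxane, 40 °C; then TsOH·H2O (10 mol %), 50 °C
Reagents that add atoms: none
Why: Tsuji-type deallylative decarboxylation in which zerovalent palladium formed in situ ionises the allyl ester, formate reduces the allyl unit to propene and β-keto acid 13 loses CO2 to enediol 14, which ketonises to the conjugated aryl ketone; C3 is set here under thermodynamic control, the acid stage equilibrating the ketol through its enol to the 2,3-trans epimer (2-aryl and 3-hydroxyl both equatorial, OH···O=C4 hydrogen bond), while C2 is safe because no base is present and the 4'-oxygen is benzylated.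

**Step 8**
Reactants: 15 penta-O-benzyl gericudranin D
Product: 16 gericudranin D
Conditions: H2 (1 atm), 10% Pd/C, EtOAc–MeOH, 23 °C
Reagents that add atoms: none
Why: Hydrogenolysis of the five aryl benzyl ethers under neutral conditions at room temperature, which should leave the C4 ketone, the benzylic C2–O1 bond and both stereocentres untouched if hydrogen uptake is stopped at the calculated amount.

**Compound list**

1 | 2,4,6-trihydroxybenzaldehyde | O=Cc1c(O)cc(O)cc1O | starting material
2 | 4-benzyloxybenzyl alcohol | OCc1ccc(OCc2ccccc2)cc1 | starting material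
3 | 3,5-bis(4-benzyloxybenzyl)-2,4,6-trihydroxybenzaldehyde | O=Cc1c(O)c(Cc2ccc(OCc3ccccc3)cc2)c(O)c(Cc2ccc(OCc3ccccc3)cc2)c1O | intermediate
4 | 2,4-bis(benzyloxy)-3,5-bis(4-benzyloxybenzyl)-6-hydroxybenzaldehyde | O=Cc1c(OCc2ccccc2)c(Cc2ccc(OCc3ccccc3)cc2)c(OCc2ccccc2)c(Cc2ccc(OCc3ccccc3)cc2)c1O | intermediate
5 | dichloroacetic acid | OC(=O)C(Cl)Cl | starting material
6 | allyl alcohol | OCC=C | starting material
7 | allyl dichloroacetate | C=CCOC(=O)C(Cl)Cl | intermediate
8 | 4-benzyloxybenzaldehyde | O=Cc1ccc(OCc2ccccc2)cc1 | starting material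
9 | allyl 2-chloro-3-(4-benzyloxyphenyl)oxirane-2-carboxylate (racemic; not isolated) | C=CCOC(=O)C1(Cl)OC1c1ccc(OCc2ccccc2)cc1 | intermediate
10 | allyl 3-chloro-3-(4-benzyloxyphenyl)-2-oxopropanoate (racemic) | C=CCOC(=O)C(=O)C(Cl)c1ccc(OCc2ccccc2)cc1 | intermediate
11 | allyl 3-(4-benzyloxyphenyl)-3-[3,5-bis(benzyloxy)-2,4-bis(4-benzyloxybenzyl)-6-formylphenoxy]-2-oxopropanoate (racemic) | O=Cc1c(OCc2ccccc2)c(Cc2ccc(OCc3ccccc3)cc2)c(OCc2ccccc2)c(Cc2ccc(OCc3ccccc3)cc2)c1OC(C(=O)C(=O)OCC=C)c1ccc(OCc2ccccc2)cc1 | intermediate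
12 | allyl (2R,3R)-5,7-bis(benzyloxy)-6,8-bis(4-benzyloxybenzyl)-2-(4-benzyloxyphenyl)-3-hydroxy-4-oxochromane-3-carboxylate (3-hydroxyl trans to the 2-aryl group) | O=C1c2c(OCc3ccccc3)c(Cc3ccc(OCc4ccccc4)cc3)c(OCc3ccccc3)c(Cc3ccc(OCc4ccccc4)cc3)c2O[C@H](c2ccc(OCc3ccccc3)cc2)[C@]1(O)C(=O)OCC=C | intermediate
13 | (2R,3R)-5,7-bis(benzyloxy)-6,8-bis(4-benzyloxybenzyl)-2-(4-benzyloxyphenyl)-3-hydroxy-4-oxochromane-3-carboxylic acid (not isolated) | O=C1c2c(OCc3ccccc3)c(Cc3ccc(OCc4ccccc4)cc3)c(OCc3ccccc3)c(Cc3ccc(OCc4ccccc4)cc3)c2O[C@H](c2ccc(OCc3ccccc3)cc2)[C@]1(O)C(=O)O | intermediate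
14 | (2R)-5,7-bis(benzyloxy)-6,8-bis(4-benzyloxybenzyl)-2-(4-benzyloxyphenyl)-2H-chromene-3,4-diol (not isolated) | OC1=C(O)[C@@H](c2ccc(OCc3ccccc3)cc2)Oc2c(Cc3ccc(OCc4ccccc4)cc3)c(OCc3ccccc3)c(Cc3ccc(OCc4ccccc4)cc3)c(OCc3ccccc3)c12 | intermediate
15 | penta-O-benzyl gericudranin D: (2R,3R)-5,7-bis(benzyloxy)-6,8-bis(4-benzyloxybenzyl)-2-(4-benzyloxyphenyl)-3-hydroxychroman-4-one | O=C1c2c(OCc3ccccc3)c(Cc3ccc(OCc4ccccc4)cc3)c(OCc3ccccc3)c(Cc3ccc(OCc4ccccc4)cc3)c2O[C@H](c2ccc(OCc3ccccc3)cc2)[C@H]1O | intermediate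
16 | gericudranin D: (2R,3R)-3,5,7-trihydroxy-6,8-bis(4-hydroxybenzyl)-2-(4-hydroxyphenyl)chroman-4-one | O=C1c2c(O)c(Cc3ccc(O)cc3)c(O)c(Cc3ccc(O)cc3)c2O[C@H](c2ccc(O)cc2)[C@H]1O | target

**Totals and risks**

Total steps: 8. Longest linear sequence: 6 steps (steps 1, 2, 5, 6, 7, 8).

Step 6 (Proposed new method). Several processes may defeat it:
- the carbene may not engage the aldehyde, which is flanked by two ortho oxygens and deactivated by three donors;
- the acidic enol form of 11 may keep the carbene protonated;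
- enolate addition to the formyl group (aldol) may overtake the benzoin closure;
- facial selection may be poor.

The fallback uses known chemistry, sets out from 4 and rejoins the route at 15. The free hydroxyl of 4 is protected (NaH, MOMCl, DMF) to give the MOM ether F1. MeMgBr in THF gives the carbinol F2, and Dess–Martin oxidation gives the acetophenone F3. Claisen–Schmidt condensation with 8 (KOH, EtOH) gives the (E)-chalcone F4. Juliá–Colonna epoxidation (poly-L-leucine, urea–H2O2, DBU, THF) should give the (αR,βS)-epoxychalcone F5. HCl in MeOH–THF removes the MOM group to the 2'-hydroxy epoxychalcone F6, whose phenol opens the epoxide at the benzylic carbon with inversion (6-endo) to give 15; step 8 then follows.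

Step 5. Enolisation and self-condensation of 10, or base-mediated aldol closure of the product onto the formyl group (Rap–Stoermer-type), may compete with O-alkylation of the hindered, chelated phenoxide. The fallback sets out from 8 and 4 and rejoins at 11. Darzens condensation of 8 with allyl chloroacetate (t-BuOK, THF) gives the trans-glycidate F7. Phenol 4 opens it at the 4-alkoxybenzylic carbon under mild Lewis acid catalysis (Zn(OTf)2, CH2Cl2) to give the α-hydroxy ester F8 as a diastereomer mixture, and Dess–Martin oxidation of the secondary alcohol returns 11.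

Step 7. Protonation of enediol 14 may occur on the face away from the 2-aryl group and leave the 2,3-cis ketol, and acid equilibration at C3 may then be slow or costly; C-allylation of the palladium enolate is a lesser risk. The fallback turns the cis preference into an asset, sets out from 11 and rejoins at 16.
- Step 6 is run with the antipodal triazolium salt to give the (2S,3S)-chromanone ester F9.
- The palladium and formic acid treatment without the acid stage passes through the keto acid F10 and the enediol F11, and should give the 2,3-cis ketol F12 with 3R configuration.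
- Hydrogenolysis as in step 8 gives the (2S,3R)-pentaphenol F13.
- Gentle warming in aqueous ethanol then lets ring C open and reclose at O1–C2 through the 4'-quinone methide, a known behaviour of dihydroflavonols with a free 4'-hydroxyl. C3 is not touched, and C2 should settle in the more stable trans arrangement, which is 16.

**Further compounds**

F1 | step 6 | 2,4-bis(benzyloxy)-3,5-bis(4-benzyloxybenzyl)-6-(methoxymethoxy)benzaldehyde | O=Cc1c(OCc2ccccc2)c(Cc2ccc(OCc3ccccc3)cc2)c(OCc2ccccc2)c(Cc2ccc(OCc3ccccc3)cc2)c1OCOC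
F2 | step 6 | 1-[2,4-bis(benzyloxy)-3,5-bis(4-benzyloxybenzyl)-6-(methoxymethoxy)phenyl]ethanol (racemic) | CC(O)c1c(OCc2ccccc2)c(Cc2ccc(OCc3ccccc3)cc2)c(OCc2ccccc2)c(Cc2ccc(OCc3ccccc3)cc2)c1OCOC
F3 | step 6 | 1-[2,4-bis(benzyloxy)-3,5-bis(4-benzyloxybenzyl)-6-(methoxymethoxy)phenyl]ethanone | CC(=O)c1c(OCc2ccccc2)c(Cc2ccc(OCc3ccccc3)cc2)c(OCc2ccccc2)c(Cc2ccc(OCc3ccccc3)cc2)c1OCOC
F4 | step 6 | (E)-1-[2,4-bis(benzyloxy)-3,5-bis(4-benzyloxybenzyl)-6-(methoxymethoxy)phenyl]-3-(4-benzyloxyphenyl)prop-2-en-1-one | O=C(/C=C/c1ccc(OCc2ccccc2)cc1)c1c(OCc2ccccc2)c(Cc2ccc(OCc3ccccc3)cc2)c(OCc2ccccc2)c(Cc2ccc(OCc3ccccc3)cc2)c1OCOC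
F5 | step 6 | [2,4-bis(benzyloxy)-3,5-bis(4-benzyloxybenzyl)-6-(methoxymethoxy)phenyl][(2R,3S)-3-(4-benzyloxyphenyl)oxiran-2-yl]methanone | O=C([C@@H]1O[C@H]1c1ccc(OCc2ccccc2)cc1)c1c(OCc2ccccc2)c(Cc2ccc(OCc3ccccc3)cc2)c(OCc2ccccc2)c(Cc2ccc(OCc3ccccc3)cc2)c1OCOC
F6 | step 6 | [2,4-bis(benzyloxy)-3,5-bis(4-benzyloxybenzyl)-6-hydroxyphenyl][(2R,3S)-3-(4-benzyloxyphenyl)oxiran-2-yl]methanone (not isolated) | O=C([C@@H]1O[C@H]1c1ccc(OCc2ccccc2)cc1)c1c(OCc2ccccc2)c(Cc2ccc(OCc3ccccc3)cc2)c(OCc2ccccc2)c(Cc2ccc(OCc3ccccc3)cc2)c1O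
F7 | step 5 | allyl trans-3-(4-benzyloxyphenyl)oxirane-2-carboxylate (racemic, one enantiomer drawn) | C=CCOC(=O)[C@@H]1O[C@H]1c1ccc(OCc2ccccc2)cc1
F8 | step 5 | allyl 3-(4-benzyloxyphenyl)-3-[3,5-bis(benzyloxy)-2,4-bis(4-benzyloxybenzyl)-6-formylphenoxy]-2-hydroxypropanoate (racemic diastereomer mixture) | O=Cc1c(OCc2ccccc2)c(Cc2ccc(OCc3ccccc3)cc2)c(OCc2ccccc2)c(Cc2ccc(OCc3ccccc3)cc2)c1OC(C(O)C(=O)OCC=C)c1ccc(OCc2ccccc2)cc1
F9 | step 7 | allyl (2S,3S)-5,7-bis(benzyloxy)-6,8-bis(4-benzyloxybenzyl)-2-(4-benzyloxyphenyl)-3-hydroxy-4-oxochromane-3-carboxylate | O=C1c2c(OCc3ccccc3)c(Cc3ccc(OCc4ccccc4)cc3)c(OCc3ccccc3)c(Cc3ccc(OCc4ccccc4)cc3)c2O[C@@H](c2ccc(OCc3ccccc3)cc2)[C@@]1(O)C(=O)OCC=C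
F10 | step 7 | (2S,3S)-5,7-bis(benzyloxy)-6,8-bis(4-benzyloxybenzyl)-2-(4-benzyloxyphenyl)-3-hydroxy-4-oxochromane-3-carboxylic acid (not isolated) | O=C1c2c(OCc3ccccc3)c(Cc3ccc(OCc4ccccc4)cc3)c(OCc3ccccc3)c(Cc3ccc(OCc4ccccc4)cc3)c2O[C@@H](c2ccc(OCc3ccccc3)cc2)[C@@]1(O)C(=O)O
F11 | step 7 | (2S)-5,7-bis(benzyloxy)-6,8-bis(4-benzyloxybenzyl)-2-(4-benzyloxyphenyl)-2H-chromene-3,4-diol (not isolated) | OC1=C(O)[C@H](c2ccc(OCc3ccccc3)cc2)Oc2c(Cc3ccc(OCc4ccccc4)cc3)c(OCc3ccccc3)c(Cc3ccc(OCc4ccccc4)cc3)c(OCc3ccccc3)c12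
F12 | step 7 | (2S,3R)-5,7-bis(benzyloxy)-6,8-bis(4-benzyloxybenzyl)-2-(4-benzyloxyphenyl)-3-hydroxychroman-4-one (2,3-cis) | O=C1c2c(OCc3ccccc3)c(Cc3ccc(OCc4ccccc4)cc3)c(OCc3ccccc3)c(Cc3ccc(OCc4ccccc4)cc3)c2O[C@@H](c2ccc(OCc3ccccc3)cc2)[C@H]1O
F13 | step 7 | (2S,3R)-3,5,7-trihydroxy-6,8-bis(4-hydroxybenzyl)-2-(4-hydroxyphenyl)chroman-4-one (2,3-cis) | O=C1c2c(O)c(Cc3ccc(O)cc3)c(O)c(Cc3ccc(O)cc3)c2O[C@@H](c2ccc(O)cc2)[C@H]1O
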